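(Readings and results are simulated with constants of no real substance; noise was put on by code.)

Amounts of gas, not minutes, place the target in these flasks. Both steps take one dissolved gas molecule, so a molecule arriving in solution faces a fork: substrate or target. The odds at that fork depend on the amounts of substrate and target, with s the selectivity factor, the attack on target per molecule relative to that on substrate. They do not depend on how much gas is dissolved. The target fraction p therefore follows the **gas dose** g, the gas taken up per substrate charged.

| flask | substrate | gas phase | remark | time |
|---|---|---|---|---|
| north-east | 0.034 M | 17 mM (held) | run made earlier |  |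
| north-west | 0.47 M | 17 mM (held) | run made earlier |  |
| epsilon | 0.30 M | 17 mM (held) |  | 25 min |
| alpha | 0.10 M | 17 mM (held) |  | 25 min |
| beta | 0.060 M | 17 mM (held) |  | 25 min |
| gamma | 0.025 M | 17 mM (held) |  | 25 min |

| north-east: time / min | north-east: target / % | north-west: time / min | north-west: target / % |
|---|---|---|---|
| 2.00 | 12.1 | 2.00 | 3.9 |
| 6.00 | 38.5 | 4.00 | 8.6 |
| 12.0 | 47.1 | 8.00 | 14.1 |
| 20.0 | 34.3 | 12.0 | 22.9 |
| 25.0 | 26.3 | 25.0 | 36.3 |

(standard deviation of a reading: 1 percentage point)

- the flasks put in order of amount of target, in percent of the substrate charged, best first, at 25 min (epsilon / alpha / beta / gamma)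
- the amount of target, in percent of the substrate charged of the flask you put first, at 25 min
- the amount of target, in percent of the substrate charged of the flask you put last, at 25 min

- at the start none of the gas is dissolved
- reactions considered so far: substrate + dissolved gas -> target; gas phase <-> dissolved gas; dissolved gas + target -> over-reacted product; dissolved gas + target -> over-reaction product

How large is s? With s = 0.5, integrating the fork gives p = g(1 − g/2), with a top of p = 0.5 at one gas per substrate. The north-east reading of 47.1% at 12.0 min lies close to that top, so this reckoning keeps the curve's shape and scales its top to that reading.

What dose can each flask receive? The north-west flask, with its large charge, had made target at about 8.97 mM min⁻¹ by 12.0 min, which is read here as the pace of gas transfer, the rate-limiting step there. Epsilon at that pace receives g = 0.747 in 25 min, short of the top, and the curve gives 44.1%.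

Gamma, charged with less substrate than north-east, should stand further past the top, below north-east's 26.3%. Alpha's cap of 2.24 lets it pass the top, and this reckoning leaves its place beside epsilon open.

The forecast gives epsilon > alpha > beta > gamma, with 44% first and 23% last, on the ground that “A gas balance over 25 min gives about 215 mM uptake for epsilon”.

The flasks give epsilon > alpha > beta > gamma, with 43.6% first and 22.8% last.

    substrate + dissolved gas → target (k = 0.177 M⁻¹ s⁻¹)
    gas phase ⇌ dissolved gas, rate k2*(csat - [dissolved gas]) (kL = 0.0107 s⁻¹)
    dissolved gas + target → over-reacted product (k = 0.0767 M⁻¹ s⁻¹)
    dissolved gas + target → over-reaction product (k = 0.0286 M⁻¹ s⁻¹)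

Epsilon at 25.0 min still holds 42.1% of its substrate, and counting both over-reaction routes its gas dose, in percent of the substrate charged, is 72.2%, close to the 74.7% reckoned from the north-west pace. A neighbour of gamma charged with 0.062 M took up a gas dose of 154% of its substrate charged by 25.0 min, for which the curve gives 33.4%, and that flask holds 32.7%.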